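**Plan**

1. Locants (abietane-type): ring B = C5–C6–C7(=O)–C8=C9–C10; quinone ring = C8, C9, C11(=O), C12(OH), C13(i-Pr), C14(=O); C10 carries CH3 (C20) and the C1–C2–C3 ester arm; C5 carries the isopropenyl group (C4).
2. Retrosynthetic cuts, in order: O12–CH3 and the quinone oxidation level (back to the 11,12,14-trimethoxyarene); C5–C4 (conjugate addition); C6 taken out of ring B (cuts C5–C6 and C6–C7, leaving the C5–C7 bond of an indan-1-one); C10–C20; C9–C10; C5–C10 (ketone acylation); C7–C8; C13–isopropyl.
3. Forward order: the arene (later the quinone ring) first, then the five-membered indenone ring (C7, C5, C10, C9, C8), then a cyclopropane on C7–C5, then ring B by one-carbon ring enlargement, then the C5 substituent, last the quinone and the free 12-OH.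
4. Stereochemistry: C10 (S) from a copper-catalysed asymmetric conjugate addition of Me3Al to the planar indenone (ligand control); C5 (S) from a rhodium/(S)-BINAP-catalysed 1,4-addition of isopropenyl to the ring-B enone, matched with approach anti to the propanoate arm.
5. Enabling feature: ring B is the ketone ring of a 1-tetralone whose only unsubstituted carbon, C6, lies between the C7 carbonyl and C5. Without C6 it is a 3,3-disubstituted indan-1-one, which the arene assembles in the right orientation (acylation at C8, closure at C9) and in which C10 is the β-carbon of an enone. Re-inserting C6 through the C7 enol ether leaves the C5=C6 enone that accepts the isopropenyl group.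

Key step: step 8

Assumption: electrophilic substitution of 5 is taken to occur at the ring carbon para to the central methoxy group (future C8), by analogy with the behaviour expected for the 3-methyl analogue.

**Route**

Step 1
Reactants: 1 1,2,4-trimethoxybenzene; 2 acetone
Product: 4 2-(2,3,6-trimethoxyphenyl)propan-2-ol, via aryllithium 3 (not isolated)
Conditions: n-BuLi, THF, 0 °C to rt; 2, −78 °C to rt; H2O
Reagents that add atoms: none
Why: Directed ortho-lithiation of 1 should take place at C3, the carbon flanked by two methoxy groups, and the aryllithium adds to the carbonyl group of acetone (1,2-addition), which places the future C13 side chain between O12 and O14 without a stereocentre.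

Step 2
Reactants: 4 2-(2,3,6-trimethoxyphenyl)propan-2-ol
Product: 5 1,2,4-trimethoxy-3-(propan-2-yl)benzene
Conditions: Et3SiH, CF3CO2H, CH2Cl2, 0 °C to rt
Reagents that add atoms: none
Why: Ionic hydrogenation, in which acid ionises the tertiary benzylic alcohol and Et3SiH transfers hydride to the cation.

Step 3
Reactants: 5 1,2,4-trimethoxy-3-(propan-2-yl)benzene
Product: 6 1-[2,4,5-trimethoxy-3-(propan-2-yl)phenyl]ethan-1-one
Conditions: AcCl, SnCl4, CH2Cl2, −20 to 0 °C
Reagents that add atoms: acetyl chloride, CC(Cl)=O
Why: Friedel–Crafts acylation at the more nucleophilic free position (ortho to the 4-methoxy and para to the 2-methoxy group, the future C8) forms the C7–C8 bond and brings in C5 as the acetyl methyl group.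

Step 4
Reactants: 6 aryl methyl ketone; 7 methyl 4-chloro-4-oxobutanoate
Product: 8 methyl 4,6-dioxo-6-[2,4,5-trimethoxy-3-(propan-2-yl)phenyl]hexanoate
Conditions: MgBr2·OEt2, i-Pr2NEt, CH2Cl2, 0 °C to rt
Reagents that add atoms: none
Why: Soft enolisation of the aryl methyl ketone and C-acylation of the magnesium enolate by the acid chloride (crossed Claisen-type acylation) should give the 1,3-diketone, forming the C5–C10 bond and bringing in C10 with the C1–C3 ester arm.

Step 5
Reactants: 8 1,3-diketone
Product: 9 methyl 3-[4,5,7-trimethoxy-1-oxo-6-(propan-2-yl)-1H-inden-3-yl]propanoate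
Conditions: CF3SO3H, CH2Cl2, 0 °C to rt
Reagents that add atoms: none
Why: Acid-mediated cyclodehydration of a 1-aryl-1,3-diketone (intramolecular Friedel–Crafts hydroxyalkylation by the activated C10 carbonyl at C9, the only free arene carbon, then loss of water) should give the 3-substituted inden-1-one and with it the C9–C10 bond.

Step 6
Reactants: 9 indenone
Product: 11 methyl 3-[(1S)-4,6,7-trimethoxy-1-methyl-5-(propan-2-yl)-3-(trimethylsilyloxy)-1H-inden-1-yl]propanoate, via aluminium enolate 10 (not isolated)
Conditions: Me3Al, CuTC (Cu(O2CC4H3S), 5 mol %), BINOL-derived N,N-bis(1-phenylethyl)phosphoramidite (10 mol %), Et2O, −30 °C; then TMSOTf, −30 to 0 °C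
Reagents that add atoms: trimethylaluminium, C[Al](C)C; trimethylsilyl trifluoromethanesulfonate, C[Si](C)(C)OS(=O)(=O)C(F)(F)F
Why: Copper-catalysed asymmetric conjugate addition of a trialkylaluminium reagent to a β-substituted cyclic enone sets the C10 quaternary stereocentre under ligand control (the ligand enantiomer used is the one that delivers CH3 to the Re face of C10, which gives S, to be fixed in a pilot run), and O-silylation of the aluminium enolate gives the C7=C5 enol ether needed next.

Step 7
Reactants: 11 silyl enol ether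
Product: 12 methyl 3-[(6S)-2,4,5-trimethoxy-6-methyl-3-(propan-2-yl)-1a-(trimethylsilyloxy)-1,1a,6,6a-tetrahydrocyclopropa[a]inden-6-yl]propanoate
Conditions: Et2Zn, CH2I2, CH2Cl2, 0 °C to rt
Reagents that add atoms: diiodomethane, ICI
Why: Simmons–Smith cyclopropanation of the electron-rich silyl enol ether adds C6 across C7=C5; the fusion is necessarily cis, and the configuration of the two cyclopropane carbons (a mixture relative to C10 is acceptable) is lost again in step 8.

Step 8
Reactants: 12 siloxycyclopropane
Product: 14 methyl 3-[(1S)-5,7,8-trimethoxy-1-methyl-4-oxo-6-(propan-2-yl)-1,4-dihydronaphthalen-1-yl]propanoate, via β-chloro ketone 13 (not isolated)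
Conditions: FeCl3 (2.5 equiv), DMF, 0 °C to rt; then NaOAc, MeOH, reflux
Reagents that add atoms: none
Why: Trivalent iron (FeCl3 in DMF) removes one electron from the siloxycyclopropane, and the radical cation opens by β-scission of the internal C7–C5 bond shared by the three- and five-membered rings, so that the five-membered ring (C7, C5, C10, C9, C8) becomes six-membered ring B with C6 between C7 and C5 and C7 as the aryl ketone. The secondary C5 radical takes chlorine from a second FeCl3, and NaOAc then removes HCl through the C7 enolate (E1cB) to give the C5=C6 enone. The closest known reaction type is the FeCl3-mediated one-carbon ring enlargement of 1-siloxybicyclo[n.1.0]alkanes to cycloalk-2-enones. No ring is closed by a new bond: ring B arises by cleavage of the zero-atom bridge of the bicyclo[3.1.0]hexane unit. No lasting stereocentre is formed (the C5–Cl centre disappears in the elimination) and the C10 quaternary centre is not touched, so its configuration is carried through. The selectivity needed is cleavage of the internal instead of the external cyclopropane bond and oxidation of the siloxycyclopropane instead of the trimethoxyarene; the first is secured by formation of a secondary (not primary) radical with the larger strain release, the second by the low oxidising power of DMF-ligated FeCl3.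

Step 9
Reactants: 14 ring-B enone; 15 4,4,5,5-tetramethyl-2-(prop-1-en-2-yl)-1,3,2-dioxaborolane
Product: 16 methyl 3-[(1S,2S)-5,7,8-trimethoxy-1-methyl-4-oxo-6-(propan-2-yl)-2-(prop-1-en-2-yl)-1,2,3,4-tetrahydronaphthalen-1-yl]propanoate
Conditions: [Rh(OH)((S)-binap)]2 (3 mol %), Et3N, dioxane/H2O 10:1, 50 °C
Reagents that add atoms: none
Why: Rhodium-catalysed asymmetric 1,4-addition of an alkenylboron reagent (Hayashi–Miyaura reaction), in which the (S)-BINAP complex, by the facial sense that gives (S)-3-substituted cyclohexanones from cyclohex-2-enone, should deliver isopropenyl to the C5 face syn to the C10 methyl group and anti to the larger propanoate arm (Re face of C5), so that C5 is set as S by matched catalyst and substrate control.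

Step 10
Reactants: 16 trimethoxyarene ketone
Product: 17 methyl 3-[(1S,2S)-7-methoxy-1-methyl-4,5,8-trioxo-6-(propan-2-yl)-2-(prop-1-en-2-yl)-1,2,3,4,5,8-hexahydronaphthalen-1-yl]propanoate
Conditions: (NH4)2Ce(NO3)6, MeCN/H2O 2:1, 0 °C
Reagents that add atoms: water, O
Why: Oxidative demethylation of the para-dimethoxy pair (C11/C14) by tetravalent cerium should give the 1,4-quinone with both carbonyl oxygens taken from water, while the C12 methoxy group stays as a vinylogous ester and the alkene, ketone and ester are not attacked at 0 °C.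

Step 11
Reactants: 17 methoxyquinone
Product: 18 methyl 3-[(1S,2S)-7-hydroxy-1-methyl-4,5,8-trioxo-6-(propan-2-yl)-2-(prop-1-en-2-yl)-1,2,3,4,5,8-hexahydronaphthalen-1-yl]propanoate (target)
Conditions: BCl3 (2.5 equiv), CH2Cl2, −78 to −30 °C; aq NaHCO3, then pH 4 buffer
Reagents that add atoms: none
Why: BCl3 chelates the C11 carbonyl and the C12 methoxy oxygen, and chloride cleaves the O–CH3 bond of this vinylogous ester (Lewis-acid ether cleavage next to a carbonyl group) at low temperature, where the saturated methyl ester and the isopropenyl group should not react and no stereocentre is touched.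

**Compound list**

1 | 1,2,4-trimethoxybenzene | COc1ccc(OC)c(OC)c1 | starting material
2 | acetone | CC(C)=O | starting material
3 | (2,3,6-trimethoxyphenyl)lithium | [Li]c1c(OC)ccc(OC)c1OC | intermediate (not isolated)
4 | 2-(2,3,6-trimethoxyphenyl)propan-2-ol | CC(C)(O)c1c(OC)ccc(OC)c1OC | intermediate
5 | 1,2,4-trimethoxy-3-(propan-2-yl)benzene | CC(C)c1c(OC)ccc(OC)c1OC | intermediate
6 | 1-[2,4,5-trimethoxy-3-(propan-2-yl)phenyl]ethan-1-one | CC(=O)c1cc(OC)c(OC)c(C(C)C)c1OC | intermediate
7 | methyl 4-chloro-4-oxobutanoate | COC(=O)CCC(Cl)=O | starting material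
8 | methyl 4,6-dioxo-6-[2,4,5-trimethoxy-3-(propan-2-yl)phenyl]hexanoate | COC(=O)CCC(=O)CC(=O)c1cc(OC)c(OC)c(C(C)C)c1OC | intermediate
9 | methyl 3-[4,5,7-trimethoxy-1-oxo-6-(propan-2-yl)-1H-inden-3-yl]propanoate | COC(=O)CCC1=CC(=O)c2c(OC)c(C(C)C)c(OC)c(OC)c12 | intermediate
10 | dimethylaluminium enolate (O–AlMe2 on C7) of the (S)-3-methylindanone, quaternary carbon S | COC(=O)CC[C@@]1(C)C=C(O[Al](C)C)c2c(OC)c(C(C)C)c(OC)c(OC)c12 | intermediate (not isolated)
11 | methyl 3-[(1S)-4,6,7-trimethoxy-1-methyl-5-(propan-2-yl)-3-(trimethylsilyloxy)-1H-inden-1-yl]propanoate | COC(=O)CC[C@@]1(C)C=C(O[Si](C)(C)C)c2c(OC)c(C(C)C)c(OC)c(OC)c12 | intermediate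
12 | methyl 3-[(6S)-2,4,5-trimethoxy-6-methyl-3-(propan-2-yl)-1a-(trimethylsilyloxy)-1,1a,6,6a-tetrahydrocyclopropa[a]inden-6-yl]propanoate (cis-fused cyclopropane, both diastereomers relative to C6; cyclopropane carbons left unspecified) | COC(=O)CC[C@@]1(C)C2CC2(O[Si](C)(C)C)c2c(OC)c(C(C)C)c(OC)c(OC)c12 | intermediate
13 | methyl 3-[(1R)-2-chloro-5,7,8-trimethoxy-1-methyl-4-oxo-6-(propan-2-yl)-1,2,3,4-tetrahydronaphthalen-1-yl]propanoate (both C2 epimers; the descriptor at C1 is R only because Cl changes the ranking, the spatial arrangement is that of 12 and 14) | COC(=O)CC[C@@]1(C)C(Cl)CC(=O)c2c(OC)c(C(C)C)c(OC)c(OC)c12 | intermediate (not isolated)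
14 | methyl 3-[(1S)-5,7,8-trimethoxy-1-methyl-4-oxo-6-(propan-2-yl)-1,4-dihydronaphthalen-1-yl]propanoate | COC(=O)CC[C@@]1(C)C=CC(=O)c2c(OC)c(C(C)C)c(OC)c(OC)c12 | intermediate
15 | 4,4,5,5-tetramethyl-2-(prop-1-en-2-yl)-1,3,2-dioxaborolane | CC(=C)B1OC(C)(C)C(C)(C)O1 | starting material
16 | methyl 3-[(1S,2S)-5,7,8-trimethoxy-1-methyl-4-oxo-6-(propan-2-yl)-2-(prop-1-en-2-yl)-1,2,3,4-tetrahydronaphthalen-1-yl]propanoate | C=C(C)[C@@H]1CC(=O)c2c(OC)c(C(C)C)c(OC)c(OC)c2[C@@]1(C)CCC(=O)OC | intermediate
17 | methyl 3-[(1S,2S)-7-methoxy-1-methyl-4,5,8-trioxo-6-(propan-2-yl)-2-(prop-1-en-2-yl)-1,2,3,4,5,8-hexahydronaphthalen-1-yl]propanoate | C=C(C)[C@@H]1CC(=O)C2=C(C(=O)C(OC)=C(C(C)C)C2=O)[C@@]1(C)CCC(=O)OC | intermediate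
18 | methyl 3-[(1S,2S)-7-hydroxy-1-methyl-4,5,8-trioxo-6-(propan-2-yl)-2-(prop-1-en-2-yl)-1,2,3,4,5,8-hexahydronaphthalen-1-yl]propanoate | C=C(C)[C@@H]1CC(=O)C2=C(C(=O)C(O)=C(C(C)C)C2=O)[C@@]1(C)CCC(=O)OC | target

Total step count: 11. Longest linear sequence: 11 steps (1 to 18).

**Steps most likely to fail**

Step 5 (indenone by cyclodehydration). The process at risk is the ring closure at C9: O-protonation of the aryl ketone lowers the nucleophilicity of the arene, and the γ-keto ester may be diverted into enol-lactone formation instead. The fallback sets out from 5 and returns at 9. Doebner condensation of commercial methyl 4-oxobutanoate with malonic acid (pyridine, piperidine) should give (E)-6-methoxy-6-oxohex-2-enoic acid F1. Activation with (CF3CO)2O and acylation of 5 at C8 should give methyl (E)-6-oxo-6-[2,4,5-trimethoxy-3-(propan-2-yl)phenyl]hex-4-enoate F2. CF3SO3H should then close this aryl vinyl ketone at C9 (Nazarov-type cyclisation) to racemic methyl 3-[4,6,7-trimethoxy-3-oxo-5-(propan-2-yl)-2,3-dihydro-1H-inden-1-yl]propanoate F3, and dehydrogenation with IBX (DMSO, 70 °C) leads back to 9.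

Step 6 (quaternary C10). The process at risk is facial discrimination on the planar benzo-fused enone, together with slow conjugate addition beside the peri C11 methoxy group (1,2-addition then competes). The fallback sets out from 9 and returns at 11. Me2CuLi (Et2O, −78 °C; aqueous NH4Cl) should give racemic methyl 3-[4,6,7-trimethoxy-1-methyl-3-oxo-5-(propan-2-yl)-2,3-dihydro-1H-inden-1-yl]propanoate F4. Preparative chromatography on a chiral stationary phase should provide methyl 3-[(1S)-4,6,7-trimethoxy-1-methyl-3-oxo-5-(propan-2-yl)-2,3-dihydro-1H-inden-1-yl]propanoate F5, which TMSOTf and Et3N convert into 11.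

Step 9 (C5). The process at risk is insertion at the β-carbon next to the quaternary centre, which may be slow enough for protodeboronation of the alkenylboronate to compete, and erosion of facial selectivity at C5. The fallback sets out from 14 and returns at 16. Isopropenylmagnesium bromide with catalytic CuBr·SMe2 and TMSCl (THF, −78 °C) should add under substrate control anti to the larger propanoate arm to give methyl 3-[(1S,2S)-5,7,8-trimethoxy-1-methyl-6-(propan-2-yl)-2-(prop-1-en-2-yl)-4-(trimethylsilyloxy)-1,2-dihydronaphthalen-1-yl]propanoate F6. Mild acid hydrolysis of the silyl enol ether and chromatographic removal of the C5 epimer lead back to 16.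

**Further compounds**

F1 | step 5 | (E)-6-methoxy-6-oxohex-2-enoic acid | COC(=O)CC/C=C/C(=O)O
F2 | step 5 | methyl (E)-6-oxo-6-[2,4,5-trimethoxy-3-(propan-2-yl)phenyl]hex-4-enoate | COC(=O)CC/C=C/C(=O)c1cc(OC)c(OC)c(C(C)C)c1OC
F3 | step 5 | racemic methyl 3-[4,6,7-trimethoxy-3-oxo-5-(propan-2-yl)-2,3-dihydro-1H-inden-1-yl]propanoate | COC(=O)CCC1CC(=O)c2c(OC)c(C(C)C)c(OC)c(OC)c12
F4 | step 6 | racemic methyl 3-[4,6,7-trimethoxy-1-methyl-3-oxo-5-(propan-2-yl)-2,3-dihydro-1H-inden-1-yl]propanoate | COC(=O)CCC1(C)CC(=O)c2c(OC)c(C(C)C)c(OC)c(OC)c12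
F5 | step 6 | methyl 3-[(1S)-4,6,7-trimethoxy-1-methyl-3-oxo-5-(propan-2-yl)-2,3-dihydro-1H-inden-1-yl]propanoate | COC(=O)CC[C@@]1(C)CC(=O)c2c(OC)c(C(C)C)c(OC)c(OC)c12
F6 | step 9 | methyl 3-[(1S,2S)-5,7,8-trimethoxy-1-methyl-6-(propan-2-yl)-2-(prop-1-en-2-yl)-4-(trimethylsilyloxy)-1,2-dihydronaphthalen-1-yl]propanoate | C=C(C)[C@@H]1C=C(O[Si](C)(C)C)c2c(OC)c(C(C)C)c(OC)c(OC)c2[C@@]1(C)CCC(=O)OC
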